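**Plan**

1. Numbering used throughout: C1 (CH–O-senecioyl), C2, C3 (CH–O-isovaleryl), C4 (CMe2), C5, C6, C7 (C=O), C8, C9 (C–Me), C10, C11 (quaternary C–Me). The cyclobutane is C5–C6–C11–C10; C7–C8–C9 bridges C6/C10 and C1–C2–C3–C4 bridges C11/C5.
2. Enabling feature: the cyclobutane bond C6–C11 joins the α-carbon of the C7 ketone to the α-carbon of the oxygenated C1, a hidden 1,4-diketone. With C1 as a ketone and C8=C9 and C2=C3 in place, each carbonyl can enolise only toward C6 or toward C11.
3. Retrosynthetic cuts, in order: the ester C–O bonds at O1 and O3; C3–O (back to a C2=C3 enone); C6–C11 (oxidative coupling of a cis-fused cyclohexenone/cycloheptenone bis-enolate); C2–C3 (Claisen condensation); C1–C2; C10–C11 and C4–C5 (double Ireland–Claisen).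
4. Forward order: cyclohexadiene from toluene cis-dihydrodiol carrying both side arms, then the seven-membered ring, then the cyclobutane as the last ring, then C3–OH, C1–OH and the two esters.
5. Stereochemistry: C5 and C10 come from the diol through two suprafacial [3,3] shifts; C6 and C11 are forced by the cis ring fusion; C3 is set by a chiral copper catalyst; C1 by intramolecular hydride delivery from the face of O3.

Key step: step 9

Assumption: (1S,2R)-3-methylcyclohexa-3,5-diene-1,2-diol (the enzymatically made cis-dihydrodiol of toluene) is taken as a commercial chiral starting material.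
Remark: C11 is an epimer mixture from step 2 to step 8 (drawn without configuration); it becomes trigonal in step 9 and is fixed there.

**Step 1**
Reactants: 1 (1S,2R)-3-methylcyclohexa-3,5-diene-1,2-diol
Product: 3 mixed diester of 1 (O1 isobutyrate; O2 propionate), via mono-isobutyrate 2 (not isolated)
Conditions: i-PrCOCl (1.0 equiv), pyridine, CH2Cl2, −40 °C; then (EtCO)2O (1.5 equiv), DMAP (cat.), 0 °C
Reagents that add atoms: isobutyryl chloride, CC(C)C(Cl)=O; propionic anhydride, CCC(=O)OC(=O)CC
Why: Regioselective acylation; the hydroxyl remote from the ring methyl (O1) is the less hindered one and should take the bulky isobutyryl group first, the hindered O2 is then acylated with anhydride/DMAP, and no stereocentre is touched.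

**Step 2**
Reactants: 3 mixed diester
Product: 7 cis dimethyl diester on a 1-methylcyclohexa-1,3-diene (C5 arm C(CH3)2CO2Me; C10 arm CH(CH3)CO2Me), via bis(silyl ketene acetal) 4 (not isolated), via bis(trimethylsilyl) ester 5 (not isolated), via diacid 6 (not isolated)
Conditions: LiN(i-Pr)2 (2.4 equiv), Me3SiCl (3 equiv), THF, −78 °C → rt, then 45 °C; MeOH; then Me3SiCHN2, PhMe/MeOH, 0 °C
Reagents that add atoms: (trimethylsilyl)diazomethane, C[Si](C)(C)C=[N+]=[N-]
Why: Double Ireland–Claisen rearrangement; each ketene acetal delivers its α-carbon suprafacially from the C–O carbon to the far alkene carbon (O2 to C10 first for the faster propionate acetal, then O1 to C5), so both new C–C bonds stand cis on the face the two oxygens occupied, which fixes C5 and C10 from the diol and builds the quaternary C4.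

**Step 3**
Reactants: 7 dimethyl diester
Product: 9 C7 allylic alcohol (C8=C9 retained), via B-alkyl-9-BBN borane 8 (not isolated)
Conditions: 9-BBN (1.2 equiv), THF, 0 °C → rt; then NaBO3·4H2O, THF/H2O, rt
Reagents that add atoms: sodium perborate, [Na+].[Na+].O[B-]1(O)OO[B-](O)(O)OO1
Why: Hydroboration of a 1,3-diene with a hindered dialkylborane; the borane should add to the less substituted C6=C7 bond from the face opposite the two arms with boron on the internal carbon C7 (away from the crowded C5), and stereoretentive oxidation gives the alcohol that later becomes the C7 ketone.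

**Step 4**
Reactants: 9 allylic alcohol diester
Product: 11 methyl ketone (C1 ketone, C2 methyl; C3 ester intact), via α-trimethylsilyl ketone 10 (not isolated)
Conditions: Me3SiCH2Li (3.3 equiv), THF/pentane, −78 → 0 °C; then MeOH, rt; aq. NH4Cl
Reagents that add atoms: (trimethylsilyl)methyllithium, [Li]C[Si](C)(C)C
Why: Methyl ketone synthesis from an ester with a silylmethyllithium; the bulky reagent should attack only the ester next to the tertiary C11 (the α-quaternary ester at C3 is shielded), the α-silyl ketone is protected as its enolate against a second addition, and methanol removes silicon.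

**Step 5**
Reactants: 11 methyl ketone
Product: 12 cis-fused bicyclic β-diketone (C1 and C3 ketones; C7–OH)
Conditions: LiN(i-Pr)2 (3.3 equiv), THF, −78 °C → rt; aq. NH4Cl
Reagents that add atoms: none
Why: Intramolecular Claisen (Dieckmann-type) condensation; the kinetic methyl enolate (C2) acylates at the C3 ester and closes the seven-membered ring, helped by the cis arms and the gem-dimethyl group and driven by deprotonation of the β-diketone.

**Step 6**
Reactants: 12 β-diketone
Product: 13 methyl enol ether (C1–OMe; C1=C2; C3 ketone)
Conditions: Me2SO4, K2CO3, acetone, rt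
Reagents that add atoms: dimethyl sulfate, COS(=O)(=O)OC
Why: O-alkylation of a cyclic β-diketone enolate with a hard electrophile should take place at the less hindered oxygen (on C1 beside the tertiary C11, not on C3 beside the quaternary C4), which sets up the reductive carbonyl transposition.

**Step 7**
Reactants: 13 methyl enol ether
Product: 15 cycloheptenone (C1 ketone; C2=C3; C7–OH), via allylic alcohol 14 (not isolated)
Conditions: i-Bu2AlH (3.5 equiv), CH2Cl2, −78 °C; then 1 M aq. HCl, THF, 0 °C
Reagents that add atoms: water, O
Why: Stork–Danheiser-type reductive transposition; hydride adds 1,2 to the vinylogous ester carbonyl (C3) and mild acid ionises the resulting allylic alcohol and hydrolyses the enol ether, leaving the ketone at C1 and the C2=C3 double bond, as in the classical route to 4,4-dimethylcyclohexenone.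

**Step 8**
Reactants: 15 cycloheptenone alcohol
Product: 16 cis-fused bis-enone (5R,10S)
Conditions: Dess–Martin periodinane, NaHCO3, CH2Cl2, 0 °C → rt
Reagents that add atoms: none
Why: Dess–Martin oxidation of the secondary allylic alcohol under buffered, non-basic conditions should give the C7 enone without epimerising the γ-carbon C10.

**Step 9**
Reactants: 16 cis-fused bis-enone
Product: 18 tricyclic bis-enone (cyclobutane closed), via dilithium bis-enolate 17 (not isolated)
Conditions: LiN(i-Pr)2 (2.3 equiv), THF, −78 → −40 °C; then Fe(acac)3 (2.4 equiv), THF, −78 °C → rt, 0.01 M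
Reagents that add atoms: none
Why: Proposed new method: kinetic double deprotonation can give only the two cross-conjugated α'-enolates (C6 of the cyclohexenone; C11 of the cycloheptenone, whose C2 and C3 are sp2 and whose C4 is quaternary), and one-electron oxidation by trivalent iron turns one of them into an α-keto radical that adds to the carbon terminus of the other enolate, the ketyl radical anion so formed being oxidised at once to the 1,4-diketone. The closest known reaction type is the oxidative coupling of ketone and enone α'-enolates by trivalent iron or divalent copper salts, known intramolecularly for five-membered, six-membered and bridged rings and intermolecularly for enone α'-enolates, but not for closing a cyclobutane onto a fully substituted carbon. The cyclobutane C5–C6–C11–C10 closes in a 4-exo-trig manner across the cis ring fusion, where C6 and C11 are 1,4-related and gauche, and no other ring is formed in this step. Both new stereocentres are dictated by the existing cis C5/C10 fusion: the bond can form only between the enolate faces on the concave side, which puts C7 and C9 on one face of the new ring and C1 and C4 on the other, so the C11 methyl and the C6 hydrogen have no alternative position. The step needs C6–C11 coupling in preference to dimerisation, O-coupling or coupling at C3 or C9; high dilution, the cross-conjugation of both enolates (no spin density at C3 or C9) and the 1,4-proximity should secure this, and the fast second oxidation makes formation of the strained bond irreversible.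

**Step 10**
Reactants: 18 tricyclic bis-enone
Product: 20 (3R)-β-hydroxy ketone (C1 ketone; C3–OH on the side of C10), via pinacol boronate 19 (not isolated)
Conditions: [Cu(MeCN)4]PF6 (5 mol %), (R,R)-QuinoxP* (6 mol %), LiOt-Bu (10 mol %), B2pin2 (1.2 equiv), MeOH (2 equiv), THF, rt; then NaBO3·4H2O, THF/H2O, 0 °C
Reagents that add atoms: sodium perborate, [Na+].[Na+].O[B-]1(O)OO[B-](O)(O)OO1
Why: Copper-catalysed enantioselective conjugate borylation of a cyclic enone followed by stereoretentive C–B oxidation; the disubstituted C2=C3 enone should react while the β,β-disubstituted C8=C9 enone does not, and because the substrate offers two nearly equivalent faces at C3 the chiral bisphosphine–copper catalyst must control the new centre, the ligand antipode being the one that delivers boron to the C3 face looking toward C10.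

**Step 11**
Reactants: 20 β-hydroxy ketone
Product: 21 C3 isovalerate with free (1R)-hydroxyl
Conditions: i-BuCHO (5 equiv), SmI2 (0.3 equiv), THF, −10 °C
Reagents that add atoms: 3-methylbutanal, CC(C)CC=O
Why: Evans–Tishchenko reduction; the samarium-bound hemiacetal formed from the C3 hydroxyl and the aldehyde delivers hydride intramolecularly to the C1 ketone from the face of the C3 oxygen, which should give the 1,3-anti diol with the isovalerate already on O3 and leave the C7 enone untouched.

**Step 12**
Reactants: 21 hydroxy isovalerate
Product: 22 target (1R,3R,5S,6R,10R,11R)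
Conditions: senecioic acid, 2,4,6-Cl3C6H2COCl, Et3N, THF, rt; then 21, DMAP, PhMe, 40 °C
Reagents that add atoms: 3-methylbut-2-enoic acid, CC(C)=CC(=O)O
Why: Yamaguchi esterification of the hindered secondary alcohol through the mixed anhydride and DMAP, chosen to avoid the vinylketene pathway that would move the senecioate double bond out of conjugation.

**Compound list**

1 | (1S,2R)-3-methylcyclohexa-3,5-diene-1,2-diol | CC1=CC=C[C@H](O)[C@@H]1O | starting material
2 | 1-O-isobutyryl derivative of 1 (free hydroxyl beside the methyl-bearing carbon) | CC1=CC=C[C@H](OC(=O)C(C)C)[C@@H]1O | intermediate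
3 | 1-O-isobutyryl-2-O-propionyl derivative of 1 | CC1=CC=C[C@H](OC(=O)C(C)C)[C@@H]1OC(=O)CC | intermediate
4 | bis(trimethylsilyl ketene acetal) of 3 | CC1=CC=C[C@H](OC(O[Si](C)(C)C)=C(C)C)[C@@H]1OC(O[Si](C)(C)C)=CC | intermediate
5 | bis(trimethylsilyl) ester of diacid 6 | CC1=CC=C[C@@H](C(C)(C)C(=O)O[Si](C)(C)C)[C@H]1C(C)C(=O)O[Si](C)(C)C | intermediate
6 | cis diacid: cyclohexadiene C6=C7–C8=C9(Me), C5 bearing C(CH3)2CO2H, C10 bearing CH(CH3)CO2H on the same face | CC1=CC=C[C@@H](C(C)(C)C(=O)O)[C@H]1C(C)C(=O)O | intermediate
7 | dimethyl ester of 6 | CC1=CC=C[C@@H](C(C)(C)C(=O)OC)[C@H]1C(C)C(=O)OC | intermediate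
8 | C7-(9-borabicyclo[3.3.1]nonan-9-yl) adduct of 7, boron trans to the two arms | CC1=C[C@H](B2C3CCCC2CCC3)C[C@@H](C(C)(C)C(=O)OC)[C@H]1C(C)C(=O)OC | intermediate
9 | C7 allylic alcohol diester (OH trans to the arms; C8=C9) | CC1=C[C@H](O)C[C@@H](C(C)(C)C(=O)OC)[C@H]1C(C)C(=O)OC | intermediate
10 | α-trimethylsilyl ketone at C1 (present as lithium enolate) | CC1=C[C@H](O)C[C@@H](C(C)(C)C(=O)OC)[C@H]1C(C)C(=O)C[Si](C)(C)C | intermediate
11 | C1 methyl ketone with C3 methyl ester and C7–OH | CC1=C[C@H](O)C[C@@H](C(C)(C)C(=O)OC)[C@H]1C(C)C(C)=O | intermediate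
12 | cis-fused bicyclic β-diketone: ring C5–C6–C7(OH)–C8=C9(Me)–C10 fused to ring C10–C11(Me)–C1(=O)–C2–C3(=O)–C4(Me)2–C5 | CC1=C[C@H](O)C[C@@H]2[C@H]1C(C)C(=O)CC(=O)C2(C)C | intermediate
13 | methyl enol ether of 12 (C1–OMe, C1=C2, C3 ketone) | CC1=C[C@H](O)C[C@@H]2[C@H]1C(C)C(OC)=CC(=O)C2(C)C | intermediate
14 | C3 allylic alcohol from 1,2-reduction of 13 | CC1=C[C@H](O)C[C@@H]2[C@H]1C(C)C(OC)=CC(O)C2(C)C | intermediate
15 | cis-fused cycloheptenone (C1 ketone, C2=C3) with C7–OH | CC1=C[C@H](O)C[C@@H]2[C@H]1C(C)C(=O)C=CC2(C)C | intermediate
16 | (5R,10S) cis-fused bis-enone: C7(=O)–C8=C9(Me) in the six-membered ring, C1(=O)–C2=C3 in the seven-membered ring | CC1=CC(=O)C[C@@H]2[C@H]1C(C)C(=O)C=CC2(C)C | intermediate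
17 | dilithium bis-enolate of 16 (C6=C7–OLi; C11=C1–OLi) | CC1=CC(O[Li])=C[C@@H]2[C@H]1C(C)=C(O[Li])C=CC2(C)C | intermediate
18 | tricyclic bis-enone (5S,6R,10R,11R): cyclobutane C5–C6–C11–C10, C1 and C7 ketones, C2=C3 and C8=C9 | O=C1C=CC(C)(C)[C@@H]2[C@H]3C(=O)C=C(C)[C@@H]2[C@]31C | intermediate
19 | (3R)-C3 pinacol boronate of the C1 ketone | O=C1C[C@@H](B4OC(C)(C)C(C)(C)O4)C(C)(C)[C@@H]2[C@H]3C(=O)C=C(C)[C@@H]2[C@]31C | intermediate
20 | (3R)-3-hydroxy C1 ketone | O=C1C[C@@H](O)C(C)(C)[C@@H]2[C@H]3C(=O)C=C(C)[C@@H]2[C@]31C | intermediate
21 | (1R,3R) diol 3-isovalerate with free C1–OH | O[C@@H]1C[C@@H](OC(=O)CC(C)C)C(C)(C)[C@@H]2[C@H]3C(=O)C=C(C)[C@@H]2[C@]31C | intermediate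
22 | target: C1 senecioate, C3 isovalerate, C7 enone | CC(C)=CC(=O)O[C@@H]1C[C@@H](OC(=O)CC(C)C)C(C)(C)[C@@H]2[C@H]3C(=O)C=C(C)[C@@H]2[C@]31C | target

**Step count and risks**

Total step count: 12. Longest linear sequence: 12 steps (the route is linear from 1).

Steps most likely to fail:

Step 9 (proposed new method). The ring-closing C–C bond formation may be slower than intermolecular coupling or quenching of the oxidised enolate, so that dimers or recovered 16 result instead of the cyclobutane. The fallback uses known polar chemistry, sets out from 16 and returns at 18. LiN(i-Pr)2 (1.05 equiv) with Me3SiCl at −78 °C should enolise only the more accessible C6 methylene and give the silyl dienol ether F1. N-Bromosuccinimide in THF at −78 °C would convert it into the α'-bromo enone F2. KN(SiMe3)2 in THF at −78 °C would then form the C11 enolate of the cycloheptenone, which displaces bromide at C6 in an intramolecular enolate alkylation and closes the cyclobutane to 18.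

Step 2. After the first rearrangement the remaining acyloxy group is doubly allylic and may be lost by 1,4-elimination with aromatisation before the slower isobutyrate acetal rearranges; the second shift could also go to the wrong alkene terminus. The fallback sets out from 1 and returns at 7, with one rearrangement at a time and the second oxygen held as a silyl ether. t-BuMe2SiCl/imidazole would silylate O1 to the silyl ether F3, and propionic anhydride/DMAP would give the propionate F4. Ireland–Claisen rearrangement (LiN(i-Pr)2, Me3SiCl) would give the acid F5, esterified with Me3SiCHN2 to the methyl ester F6. Bu4NF would free the alcohol F7, acylated in the same flask with isobutyric anhydride to the isobutyrate F8. A second Ireland–Claisen rearrangement would give the acid F9, and Me3SiCHN2 would give 7.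

Step 10. Facial selectivity at C3 may be poor because the substrate presents two nearly equivalent enone faces, and borylation at the neopentyl β-carbon may be slow. The fallback sets out from 18 and returns at 20, forming the C3–O bond by epoxidation instead. Amine-salt-catalysed asymmetric nucleophilic epoxidation with aqueous H2O2 (9-amino-9-deoxy-epi-quinine bis(trifluoroacetate), dioxane, 35 °C) would give the cis epoxy ketone F10. SmI2 in THF/MeOH at −90 °C would then cleave the Cα–O bond to give 20.

**Further compounds**

F1 | step 9 | C7 trimethylsilyl dienol ether of 16 (C6=C7) | CC1=CC(O[Si](C)(C)C)=C[C@@H]2[C@H]1C(C)C(=O)C=CC2(C)C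
F2 | step 9 | 6-bromo derivative of 16 | CC1=CC(=O)C(Br)[C@@H]2[C@H]1C(C)C(=O)C=CC2(C)C
F3 | step 2 | 1-O-tert-butyldimethylsilyl ether of 1 | CC1=CC=C[C@H](O[Si](C)(C)C(C)(C)C)[C@@H]1O
F4 | step 2 | 2-O-propionate of F3 | CC1=CC=C[C@H](O[Si](C)(C)C(C)(C)C)[C@@H]1OC(=O)CC
F5 | step 2 | mono-rearranged acid: C10 bearing CH(CH3)CO2H, C7–OSi retained, alkenes C5=C6 and C8=C9 | CC1=C[C@@H](O[Si](C)(C)C(C)(C)C)C=C[C@H]1C(C)C(=O)O
F6 | step 2 | methyl ester of F5 | CC1=C[C@@H](O[Si](C)(C)C(C)(C)C)C=C[C@H]1C(C)C(=O)OC
F7 | step 2 | doubly allylic C7 alcohol from F6 | CC1=C[C@@H](O)C=C[C@H]1C(C)C(=O)OC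
F8 | step 2 | C7 isobutyrate of F7 | CC1=C[C@@H](OC(=O)C(C)C)C=C[C@H]1C(C)C(=O)OC
F9 | step 2 | acid ester: C5 bearing C(CH3)2CO2H, C10 bearing CH(CH3)CO2Me, diene C6=C7–C8=C9 | CC1=CC=C[C@@H](C(C)(C)C(=O)O)[C@H]1C(C)C(=O)OC
F10 | step 10 | cis C2–C3 epoxide of 18 on the face toward C10 | O=C1[C@H]4O[C@H]4C(C)(C)[C@@H]2[C@H]3C(=O)C=C(C)[C@@H]2[C@]31C
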